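## Retrosynthetic overview

1. Carbons are numbered as in labdanes (ring A = C1–C5, C10; ring B = C5–C10). The (Z)-coumarate is built last on C19–OH by Still–Gennari olefination of a phosphonoacetate; C17 comes from a Wittig reaction and C12–C16 from conjugate isoprenylation of an 8-oxo-9(11)-methylene ketone.
2. Ring A is opened at C2–C3 (and C4–C18): a sulfone-stabilised C2 carbanion on the ethano arm of C10 adds to C3 of an acrylate (C3=C4–C19O2Me) carried by C5, and the C4 ester enolate is methylated in the same flask; the sulfone is then cleaved.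
3. The monocyclic precursor comes from 2-methylcyclohex-2-enone by catalytic asymmetric conjugate addition (sets C5) with Michael trapping of the enolate (sets C10); C4 and C9 are relayed from these two centres.
4. Order of ring formation: ring B is bought as the enone; ring A is closed in the key step.
5. Enabling feature: C4 of ring A is quaternary and carries an oxygenated carbon (C19) syn-axial to the C10 methyl, and the ring-A bonds at C5 and C10 are trans-diequatorial on ring B. C3/C4/C19 can therefore be an acrylate acceptor, C2 a carbanion, and the axial C10 methyl the control element for C4.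

Key step: step 5

Remark: the target is taken as the (4R,5S,9R,10S) enantiomer of the given SMILES; the C2 epimers of 12 and the C8 epimers of 14 are carried as mixtures because both centres are destroyed in steps 6 and 8.

## Route

Step 1
Reactants: 1 2-methylcyclohex-2-en-1-one; 2 (1-bromoethenyl)trimethylsilane; 3 phenyl vinyl sulfone
Product: 6 (2R,3S)-2-methyl-2-[2-(phenylsulfonyl)ethyl]-3-[1-(trimethylsilyl)ethenyl]cyclohexan-1-one, via Grignard reagent 4 (not isolated), via magnesium enolate 5 (not isolated)
Conditions: Mg, THF (2 → 4); 1, Cu(OTf)2 (4 mol %), chiral imidazolinium chloride (NHC precursor, 5 mol %), Et2O, −30 °C; then 3, THF–DMPU, −30 → 0 °C; aq NH4Cl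
Reagents that add atoms: none
Why: Copper-catalysed asymmetric conjugate addition of a Grignard reagent to an α-substituted cyclic enone with enolate trapping, a known reaction type: the chiral NHC–copper catalyst (ligand enantiomer chosen for 3S) sets C5, and the tetrasubstituted magnesium enolate 5 undergoes Michael addition to the vinyl sulfone on the face anti to the new C5 substituent, which sets the quaternary C10 trans to it.

Step 2
Reactants: 6 (2R,3S)-2-methyl-2-[2-(phenylsulfonyl)ethyl]-3-[1-(trimethylsilyl)ethenyl]cyclohexan-1-one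
Product: 7 (2R,3S)-3-(1-iodoethenyl)-2-methyl-2-[2-(phenylsulfonyl)ethyl]cyclohexan-1-one
Conditions: NIS, MeCN–ClCH2CN (4:1), 0 °C → rt, dark
Reagents that add atoms: N-iodosuccinimide, O=C1CCC(=O)N1I
Why: Electrophilic ipso-iododesilylation of a 1,1-disubstituted vinylsilane is the standard route to 2-iodoalk-1-enes and should leave ketone, sulfone and both stereocentres untouched.

Step 3
Reactants: 7 (2R,3S)-3-(1-iodoethenyl)-2-methyl-2-[2-(phenylsulfonyl)ethyl]cyclohexan-1-one
Product: 8 ({2-[(1R,2S)-2-(1-iodoethenyl)-1-methyl-6-methylidenecyclohexyl]ethyl}sulfonyl)benzene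
Conditions: Ph3PCH3Br, KHMDS, THF, 0 °C; then 7, 0 → 60 °C
Reagents that add atoms: methyltriphenylphosphonium bromide, C[P+](c1ccccc1)(c1ccccc1)c1ccccc1.[Br-]
Why: Wittig methylenation of the α-quaternary ketone installs the C9 exocyclic alkene needed later and removes the only enolisable ketone before the carbanion chemistry of step 5; the ylide is not basic enough to deprotonate the sulfone and does not react with the vinyl iodide.

Step 4
Reactants: 8 ({2-[(1R,2S)-2-(1-iodoethenyl)-1-methyl-6-methylidenecyclohexyl]ethyl}sulfonyl)benzene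
Product: 9 methyl 2-{(1S,2R)-2-methyl-3-methylidene-2-[2-(phenylsulfonyl)ethyl]cyclohexyl}prop-2-enoate
Conditions: PdCl2(PPh3)2 (5 mol %), CO (1 atm), Et3N, MeOH–DMF, 50 °C
Reagents that add atoms: carbon monoxide, [C-]#[O+]; methanol, CO
Why: Palladium-catalysed methoxycarbonylation (oxidative addition of the vinyl iodide to zerovalent palladium, CO insertion, methanolysis) should give the 2-substituted acrylate, the nearby 1,1-disubstituted alkene being unable to intercept the organopalladium species in a favourable ring size.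

Step 5
Reactants: 9 methyl 2-{(1S,2R)-2-methyl-3-methylidene-2-[2-(phenylsulfonyl)ethyl]cyclohexyl}prop-2-enoate
Product: 12 methyl (1R,4aR,8aS)-1,4a-dimethyl-5-methylidene-3-(phenylsulfonyl)decahydronaphthalene-1-carboxylate (C3 epimers), via lithiated sulfone 10 (not isolated), via lithium ester enolate 11 (not isolated)
Conditions: LDA (1.1 equiv), THF–DMPU, −78 → −40 °C; then MeI (3 equiv), −78 → 0 °C
Reagents that add atoms: iodomethane, CI
Why: LDA should remove the kinetically most acidic proton, α to the sulfone at C2, and the lithiated sulfone 10 adds in conjugate fashion to the terminal C3 of the C5-bound acrylate, which closes ring A and leaves the lithium ester enolate 11 at C4, which MeI then C-alkylates in the same flask. The closest known reaction type is the Michael-initiated ring closure of a sulfonyl carbanion onto an α,β-unsaturated ester followed by alkylation of the resulting ester enolate (tandem conjugate addition–enolate trapping). Ring A closes in the 6-endo-trig mode through a chair in which the two arms on C10 and C5, trans on ring B, are both equatorial, so the ring fusion is trans. The new C4 stereocentre is controlled by the axial C10 methyl, which blocks the syn-axial face of the enolate, so MeI enters equatorially and the ester ends axial, cis to the C10 methyl; the C2 sulfone centre does not matter because it is removed in step 6. The step needs 1,4- over 1,2-selectivity (6-exo attack on the ester carbonyl) and sulfone deprotonation over γ-deprotonation of the acrylate; these are secured by the soft sulfonyl carbanion in THF–DMPU at low temperature, by the hindered tertiary C5–H, and by the absence of any ketone after step 3.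

Step 6
Reactants: 12 methyl (1R,4aR,8aS)-1,4a-dimethyl-5-methylidene-3-(phenylsulfonyl)decahydronaphthalene-1-carboxylate (C3 epimers)
Product: 13 methyl (1R,4aR,8aS)-1,4a-dimethyl-5-methylidenedecahydronaphthalene-1-carboxylate
Conditions: Na(Hg) (6 %), Na2HPO4, MeOH–THF, −20 → 0 °C
Reagents that add atoms: none
Why: Reductive desulfonylation of a secondary alkyl phenyl sulfone by electron transfer from sodium amalgam replaces the C–S bond by C–H and erases the C2 stereocentre; the hindered ester and the isolated alkene should survive.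

Step 7
Reactants: 13 methyl (1R,4aR,8aS)-1,4a-dimethyl-5-methylidenedecahydronaphthalene-1-carboxylate
Product: 14 methyl (1R,4aR,8aS)-6-hydroxy-1,4a-dimethyl-5-methylidenedecahydronaphthalene-1-carboxylate (C6 epimers)
Conditions: SeO2 (0.3 equiv), t-BuOOH (2 equiv), CH2Cl2, 0 °C → rt
Reagents that add atoms: selenium dioxide, O=[Se]=O; tert-butyl hydroperoxide, CC(C)(C)OO
Why: Selenium dioxide allylic oxidation (ene reaction followed by [2,3]-sigmatropic shift) should hydroxylate C8, the only allylic position bearing hydrogen because C10 is quaternary, with return of the double bond to C9=C11; the new C8 centre is lost in step 8.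

Step 8
Reactants: 14 methyl (1R,4aR,8aS)-6-hydroxy-1,4a-dimethyl-5-methylidenedecahydronaphthalene-1-carboxylate (C6 epimers)
Product: 15 methyl (1R,4aR,8aS)-1,4a-dimethyl-5-methylidene-6-oxodecahydronaphthalene-1-carboxylate
Conditions: Dess–Martin periodinane, NaHCO3, CH2Cl2, 0 °C
Reagents that add atoms: none
Why: Dess–Martin oxidation of the secondary allylic alcohol should give the 2-methylene ketone without touching a stereocentre.

Step 9
Reactants: 16 2-chlorobuta-1,3-diene (chloroprene); 17 (trimethylsilyl)methylmagnesium chloride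
Product: 18 2-[(trimethylsilyl)methyl]buta-1,3-diene
Conditions: NiCl2(dppp) (1 mol %), Et2O, reflux
Reagents that add atoms: none
Why: Nickel-catalysed Kumada coupling of an alkenyl chloride with a silylmethyl Grignard reagent is the standard preparation of this isoprenylsilane.

Step 10
Reactants: 15 methyl (1R,4aR,8aS)-1,4a-dimethyl-5-methylidene-6-oxodecahydronaphthalene-1-carboxylate; 18 2-[(trimethylsilyl)methyl]buta-1,3-diene
Product: 20 methyl (1R,4aR,5S,8aS)-1,4a-dimethyl-5-(3-methylidenepent-4-en-1-yl)-6-oxodecahydronaphthalene-1-carboxylate, via titanium enolate 19 (not isolated)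
Conditions: TiCl4 (1.1 equiv), CH2Cl2, −78 °C; then sat. aq NaHCO3
Reagents that add atoms: none
Why: Hosomi–Sakurai conjugate allylation: the allylsilane terminus should attack the unhindered exocyclic β-carbon of the TiCl4-activated enone and loss of silicon from the β-silyl cation unveils the 2-substituted buta-1,3-diene, so that C12–C16 arrive in one step; C9 is set by protonation of titanium enolate 19 anti to the C10 methyl and is in any case the thermodynamically preferred, equatorial epimer α to the ketone.

Step 11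
Reactants: 20 methyl (1R,4aR,5S,8aS)-1,4a-dimethyl-5-(3-methylidenepent-4-en-1-yl)-6-oxodecahydronaphthalene-1-carboxylate
Product: 21 methyl (1R,4aS,5R,8aS)-1,4a-dimethyl-6-methylidene-5-(3-methylidenepent-4-en-1-yl)decahydronaphthalene-1-carboxylate
Conditions: Ph3PCH3Br, KOtBu, THF, 0 °C → rt
Reagents that add atoms: methyltriphenylphosphonium bromide, C[P+](c1ccccc1)(c1ccccc1)c1ccccc1.[Br-]
Why: Wittig methylenation of the C8 ketone gives the exocyclic C8=C17 alkene; the epimerisable C9 centre already has its thermodynamic configuration and the hindered ester does not react.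

Step 12
Reactants: 21 methyl (1R,4aS,5R,8aS)-1,4a-dimethyl-6-methylidene-5-(3-methylidenepent-4-en-1-yl)decahydronaphthalene-1-carboxylate
Product: 22 [(1R,4aS,5R,8aS)-1,4a-dimethyl-6-methylidene-5-(3-methylidenepent-4-en-1-yl)decahydronaphthalen-1-yl]methanol
Conditions: LiAlH4, THF, 0 °C → reflux; aq NaOH work-up
Reagents that add atoms: none
Why: Hydride reduction of the axial neopentyl methyl ester to the primary alcohol; LiAlH4 does not reduce isolated alkenes or the non-polarised diene.

Step 13
Reactants: 23 methyl [bis(2,2,2-trifluoroethoxy)phosphoryl]acetate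
Product: 24 [bis(2,2,2-trifluoroethoxy)phosphoryl]acetic acid
Conditions: LiOH·H2O (1.05 equiv), THF–H2O, 0 °C; then 1 M HCl
Reagents that add atoms: lithium hydroxide monohydrate, [Li+].[OH-].O
Why: Saponification of the carboxylic methyl ester, activated by the α-phosphoryl group, at 0 °C with one equivalent of hydroxide should spare the trifluoroethyl phosphonate esters.

Step 14
Reactants: 22 [(1R,4aS,5R,8aS)-1,4a-dimethyl-6-methylidene-5-(3-methylidenepent-4-en-1-yl)decahydronaphthalen-1-yl]methanol; 24 [bis(2,2,2-trifluoroethoxy)phosphoryl]acetic acid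
Product: 25 [(1R,4aS,5R,8aS)-1,4a-dimethyl-6-methylidene-5-(3-methylidenepent-4-en-1-yl)decahydronaphthalen-1-yl]methyl [bis(2,2,2-trifluoroethoxy)phosphoryl]acetate
Conditions: EDC·HCl, DMAP (0.1 equiv), CH2Cl2, 0 °C → rt
Reagents that add atoms: none
Why: Carbodiimide-mediated Steglich esterification of the primary, neopentyl C19 alcohol with the unhindered phosphonoacetic acid.

Step 15
Reactants: 25 [(1R,4aS,5R,8aS)-1,4a-dimethyl-6-methylidene-5-(3-methylidenepent-4-en-1-yl)decahydronaphthalen-1-yl]methyl [bis(2,2,2-trifluoroethoxy)phosphoryl]acetate; 26 4-[(tert-butyldimethylsilyl)oxy]benzaldehyde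
Product: 27 [(1R,4aS,5R,8aS)-1,4a-dimethyl-6-methylidene-5-(3-methylidenepent-4-en-1-yl)decahydronaphthalen-1-yl]methyl (Z)-3-{4-[(tert-butyldimethylsilyl)oxy]phenyl}prop-2-enoate
Conditions: KHMDS, 18-crown-6, THF, −78 °C; then 26, −78 °C
Reagents that add atoms: none
Why: Still–Gennari olefination: the bis(trifluoroethyl)phosphonate anion with a crown-ether-separated potassium ion adds irreversibly and eliminates fast, which should give the (Z)-cinnamate with an aromatic aldehyde; no stereocentre of the terpene part is involved.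

Step 16
Reactants: 27 [(1R,4aS,5R,8aS)-1,4a-dimethyl-6-methylidene-5-(3-methylidenepent-4-en-1-yl)decahydronaphthalen-1-yl]methyl (Z)-3-{4-[(tert-butyldimethylsilyl)oxy]phenyl}prop-2-enoate
Product: 28 [(1R,4aS,5R,8aS)-1,4a-dimethyl-6-methylidene-5-(3-methylidenepent-4-en-1-yl)decahydronaphthalen-1-yl]methyl (Z)-3-(4-hydroxyphenyl)prop-2-enoate (CNP0131099.2)
Conditions: TBAF, AcOH, THF, 0 °C, exclusion of light
Reagents that add atoms: none
Why: Fluoride cleavage of the aryl silyl ether, buffered with acetic acid so that no free phenoxide or base can isomerise the (Z)-alkene or attack the dienes.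

## Compound list

1 | 2-methylcyclohex-2-en-1-one | CC1=CCCCC1=O | starting material
2 | (1-bromoethenyl)trimethylsilane | C=C(Br)[Si](C)(C)C | starting material
3 | phenyl vinyl sulfone | C=CS(=O)(=O)c1ccccc1 | starting material
4 | [1-(trimethylsilyl)ethenyl]magnesium bromide | C=C([Mg]Br)[Si](C)(C)C | intermediate
5 | bromomagnesium (3S)-2-methyl-3-[1-(trimethylsilyl)ethenyl]cyclohex-1-en-1-olate | CC1=C(O[Mg]Br)CCC[C@@H]1C(=C)[Si](C)(C)C | intermediate
6 | (2R,3S)-2-methyl-2-[2-(phenylsulfonyl)ethyl]-3-[1-(trimethylsilyl)ethenyl]cyclohexan-1-one | O=C1CCC[C@H](C(=C)[Si](C)(C)C)[C@@]1(C)CCS(=O)(=O)c1ccccc1 | intermediate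
7 | (2R,3S)-3-(1-iodoethenyl)-2-methyl-2-[2-(phenylsulfonyl)ethyl]cyclohexan-1-one | O=C1CCC[C@H](C(=C)I)[C@@]1(C)CCS(=O)(=O)c1ccccc1 | intermediate
8 | ({2-[(1R,2S)-2-(1-iodoethenyl)-1-methyl-6-methylidenecyclohexyl]ethyl}sulfonyl)benzene | C=C1CCC[C@H](C(=C)I)[C@@]1(C)CCS(=O)(=O)c1ccccc1 | intermediate
9 | methyl 2-{(1S,2R)-2-methyl-3-methylidene-2-[2-(phenylsulfonyl)ethyl]cyclohexyl}prop-2-enoate | C=C1CCC[C@H](C(=C)C(=O)OC)[C@@]1(C)CCS(=O)(=O)c1ccccc1 | intermediate
10 | lithiated sulfone of 9 (lithium on the carbon α to sulfur) | C=C1CCC[C@H](C(=C)C(=O)OC)[C@@]1(C)CC([Li])S(=O)(=O)c1ccccc1 | intermediate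
11 | lithium ester enolate of the ring-closed sulfone (enolate at the future quaternary carbon) | C=C1CCC[C@@H]2C(=C(OC)O[Li])CC(S(=O)(=O)c3ccccc3)C[C@@]12C | intermediate
12 | methyl (1R,4aR,8aS)-1,4a-dimethyl-5-methylidene-3-(phenylsulfonyl)decahydronaphthalene-1-carboxylate (C3 epimers) | C=C1CCC[C@@H]2[C@](C)(C(=O)OC)CC(S(=O)(=O)c3ccccc3)C[C@@]12C | intermediate
13 | methyl (1R,4aR,8aS)-1,4a-dimethyl-5-methylidenedecahydronaphthalene-1-carboxylate | C=C1CCC[C@@H]2[C@](C)(C(=O)OC)CCC[C@@]12C | intermediate
14 | methyl (1R,4aR,8aS)-6-hydroxy-1,4a-dimethyl-5-methylidenedecahydronaphthalene-1-carboxylate (C6 epimers) | C=C1C(O)CC[C@@H]2[C@](C)(C(=O)OC)CCC[C@@]12C | intermediate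
15 | methyl (1R,4aR,8aS)-1,4a-dimethyl-5-methylidene-6-oxodecahydronaphthalene-1-carboxylate | C=C1C(=O)CC[C@@H]2[C@](C)(C(=O)OC)CCC[C@@]12C | intermediate
16 | 2-chlorobuta-1,3-diene | C=CC(Cl)=C | starting material
17 | (trimethylsilyl)methylmagnesium chloride | C[Si](C)(C)C[Mg]Cl | starting material
18 | 2-[(trimethylsilyl)methyl]buta-1,3-diene | C=CC(=C)C[Si](C)(C)C | intermediate
19 | trichlorotitanium enolate of 20 (enolate between the ketone carbon and the side-chain-bearing carbon) | C=CC(=C)CCC1=C(O[Ti](Cl)(Cl)Cl)CC[C@@H]2[C@](C)(C(=O)OC)CCC[C@@]12C | intermediate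
20 | methyl (1R,4aR,5S,8aS)-1,4a-dimethyl-5-(3-methylidenepent-4-en-1-yl)-6-oxodecahydronaphthalene-1-carboxylate | C=CC(=C)CC[C@@H]1C(=O)CC[C@@H]2[C@](C)(C(=O)OC)CCC[C@@]12C | intermediate
21 | methyl (1R,4aS,5R,8aS)-1,4a-dimethyl-6-methylidene-5-(3-methylidenepent-4-en-1-yl)decahydronaphthalene-1-carboxylate | C=CC(=C)CC[C@@H]1C(=C)CC[C@@H]2[C@](C)(C(=O)OC)CCC[C@@]12C | intermediate
22 | [(1R,4aS,5R,8aS)-1,4a-dimethyl-6-methylidene-5-(3-methylidenepent-4-en-1-yl)decahydronaphthalen-1-yl]methanol | C=CC(=C)CC[C@@H]1C(=C)CC[C@@H]2[C@](C)(CO)CCC[C@@]12C | intermediate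
23 | methyl [bis(2,2,2-trifluoroethoxy)phosphoryl]acetate | COC(=O)CP(=O)(OCC(F)(F)F)OCC(F)(F)F | starting material
24 | [bis(2,2,2-trifluoroethoxy)phosphoryl]acetic acid | OC(=O)CP(=O)(OCC(F)(F)F)OCC(F)(F)F | intermediate
25 | [(1R,4aS,5R,8aS)-1,4a-dimethyl-6-methylidene-5-(3-methylidenepent-4-en-1-yl)decahydronaphthalen-1-yl]methyl [bis(2,2,2-trifluoroethoxy)phosphoryl]acetate | C=CC(=C)CC[C@@H]1C(=C)CC[C@@H]2[C@](C)(COC(=O)CP(=O)(OCC(F)(F)F)OCC(F)(F)F)CCC[C@@]12C | intermediate
26 | 4-[(tert-butyldimethylsilyl)oxy]benzaldehyde | O=Cc1ccc(O[Si](C)(C)C(C)(C)C)cc1 | starting material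
27 | [(1R,4aS,5R,8aS)-1,4a-dimethyl-6-methylidene-5-(3-methylidenepent-4-en-1-yl)decahydronaphthalen-1-yl]methyl (Z)-3-{4-[(tert-butyldimethylsilyl)oxy]phenyl}prop-2-enoate | C=CC(=C)CC[C@@H]1C(=C)CC[C@@H]2[C@](C)(COC(=O)/C=C\c3ccc(O[Si](C)(C)C(C)(C)C)cc3)CCC[C@@]12C | intermediate
28 | [(1R,4aS,5R,8aS)-1,4a-dimethyl-6-methylidene-5-(3-methylidenepent-4-en-1-yl)decahydronaphthalen-1-yl]methyl (Z)-3-(4-hydroxyphenyl)prop-2-enoate | C=CC(=C)CC[C@@H]1C(=C)CC[C@@H]2[C@](C)(COC(=O)/C=C\c3ccc(O)cc3)CCC[C@@]12C | target

## Step count and risks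

Total step count: 16. Longest linear sequence: 14 (steps 1–8, 10–12, 14–16); steps 9 and 13 are side branches.

Steps most likely to fail:

1. Step 1. The bulky 1-silylalkenyl Grignard reagent may give poor enantio-induction, or proton transfer from the first-formed sulfonyl carbanion may lead to double addition. The fallback sets out from 1 (with 2 and 3) and comes back at 6. The same three-component coupling run with the achiral catalyst CuBr·SMe2 should give the racemic trans ketone F1. Corey–Bakshi–Shibata reduction with one enantiomer of the methyl oxazaborolidine and BH3·SMe2 should turn both ketone enantiomers, under reagent control, into carbinols of the same configuration at C1: the (1R,2R,3S) alcohol F2 from the wanted enantiomer and its diastereomer, the (1R,2S,3R) alcohol F3. These are separated by chromatography, and Dess–Martin oxidation of F2 returns 6.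

2. Step 5. The carbanion may attack the ester carbonyl, the base may deprotonate the acrylate at its γ-position, or methylation may occur at the sulfonyl carbon. The fallback sets out from 9 and comes back at 13. Catalytic KOtBu in t-BuOH–THF should close ring A under thermodynamic control to the unmethylated sulfonyl ester F4. Na(Hg) with Na2HPO4 then removes the sulfone to give the unmethylated bicyclic ester F5. LDA followed by MeI methylates the only remaining acidic position from the equatorial face and gives 13.

3. Step 10. TiCl4 may cause cationic oligomerisation of the diene or self-condensation of the methylene ketone. The fallback sets out from 15 and comes back at 21. Conjugate allylation with allyltrimethylsilane and TiCl4 should give the butenyl ketone F6, and Wittig methylenation gives the methylidene compound F7. Wacker oxidation (PdCl2, CuCl, O2, DMF–H2O) of the monosubstituted alkene gives the methyl ketone F8. Kinetic enolisation on the methyl side (LDA, −78 °C) and PhNTf2 give the enol triflate F9. Stille coupling with tributyl(vinyl)stannane (Pd(PPh3)4, LiCl, THF) builds the 2-substituted diene and returns 21.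

Further compounds
F1 | step 1 | racemic trans-2-methyl-2-[2-(phenylsulfonyl)ethyl]-3-[1-(trimethylsilyl)ethenyl]cyclohexan-1-one (both enantiomers) | O=C1CCC[C@H](C(=C)[Si](C)(C)C)[C@@]1(C)CCS(=O)(=O)c1ccccc1.O=C1CCC[C@@H](C(=C)[Si](C)(C)C)[C@]1(C)CCS(=O)(=O)c1ccccc1
F2 | step 1 | (1R,2R,3S)-2-methyl-2-[2-(phenylsulfonyl)ethyl]-3-[1-(trimethylsilyl)ethenyl]cyclohexan-1-ol | O[C@@H]1CCC[C@H](C(=C)[Si](C)(C)C)[C@@]1(C)CCS(=O)(=O)c1ccccc1
F3 | step 1 | (1R,2S,3R)-2-methyl-2-[2-(phenylsulfonyl)ethyl]-3-[1-(trimethylsilyl)ethenyl]cyclohexan-1-ol | O[C@@H]1CCC[C@@H](C(=C)[Si](C)(C)C)[C@]1(C)CCS(=O)(=O)c1ccccc1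
F4 | step 5 | methyl (4aR,8aR)-4a-methyl-5-methylidene-3-(phenylsulfonyl)decahydronaphthalene-1-carboxylate (C1 and C3 epimers) | C=C1CCC[C@@H]2C(C(=O)OC)CC(S(=O)(=O)c3ccccc3)C[C@@]12C
F5 | step 5 | methyl (4aR,8aR)-4a-methyl-5-methylidenedecahydronaphthalene-1-carboxylate (C1 epimers) | C=C1CCC[C@@H]2C(C(=O)OC)CCC[C@@]12C
F6 | step 10 | methyl (1R,4aR,5S,8aS)-5-(but-3-en-1-yl)-1,4a-dimethyl-6-oxodecahydronaphthalene-1-carboxylate | C=CCC[C@@H]1C(=O)CC[C@@H]2[C@](C)(C(=O)OC)CCC[C@@]12C
F7 | step 10 | methyl (1R,4aS,5R,8aS)-5-(but-3-en-1-yl)-1,4a-dimethyl-6-methylidenedecahydronaphthalene-1-carboxylate | C=CCC[C@@H]1C(=C)CC[C@@H]2[C@](C)(C(=O)OC)CCC[C@@]12C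
F8 | step 10 | methyl (1R,4aS,5R,8aS)-1,4a-dimethyl-6-methylidene-5-(3-oxobutyl)decahydronaphthalene-1-carboxylate | CC(=O)CC[C@@H]1C(=C)CC[C@@H]2[C@](C)(C(=O)OC)CCC[C@@]12C
F9 | step 10 | methyl (1R,4aS,5R,8aS)-1,4a-dimethyl-6-methylidene-5-{3-[(trifluoromethylsulfonyl)oxy]but-3-en-1-yl}decahydronaphthalene-1-carboxylate | C=C(OS(=O)(=O)C(F)(F)F)CC[C@@H]1C(=C)CC[C@@H]2[C@](C)(C(=O)OC)CCC[C@@]12C
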